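**Strategy.** The route rests on cutting the C3–C4 bond of ring C. The α-ketol C4(=O)–C3(OH), with C4 on ring A and C3 next to the epimerisable C2 that carries ring B and O1, is the retron of a crossed benzoin reaction. In one operation a chiral triazolylidene should join the two formyl carbons of a racemic dialdehyde, close the pyranone ring, and set C2 and C3 by dynamic kinetic resolution. The precursor is an O1–C2 ether: a 2-aryl-2-aryloxyacetaldehyde whose aryloxy part is a 6-silyloxy-4-prenyloxysalicylaldehyde. All phenols are carried as TBS ethers, because the 7-O-prenyl ether would not survive acid.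

Key step: step 9

**Remarks and assumptions**

- The target is the 2,3-trans (2R,3R) isomer, the 7-O-prenyl ether of (+)-taxifolin. Flavanone numbering is used (O1, C2, C3, C4; rings A, B, C). TBS = tert-butyldimethylsilyl; prenyl = 3-methylbut-2-en-1-yl.
- Protecting groups: acetal-type phenol protection such as MOM must be removed with Brønsted acid, under which an aryl prenyl ether on the electron-poor O7 is expected to ionise. The three phenols are therefore TBS ethers, released at the end with buffered fluoride.
- The ester and the aryl aldehyde are both reduced and then both re-oxidised, so no carbonyl masking is needed.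
- Compound 2 is also commercially available; buying it saves step 1.
- The absolute sense of induction in step 9 cannot be predicted. Both antipodes of the precatalyst are available, and the one that gives the 2R series is to be used.

**Route**

Step 1
Reactants: 1 3,4-dihydroxyphenylacetic acid
Product: 2 methyl 3,4-dihydroxyphenylacetate
Conditions: MeOH, H2SO4 (cat.), reflux
Reagents that add atoms: methanol, CO
Why: Fischer esterification in excess methanol; the catechol is inert to acidic methanol and no stereocentre is involved.

Step 2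
Reactants: 2 methyl 3,4-dihydroxyphenylacetate
Product: 3 methyl 2-[3,4-bis(tert-butyldimethylsilyloxy)phenyl]acetate
Conditions: TBSCl (2.4 equiv), imidazole, DMF, rt
Reagents that add atoms: tert-butyldimethylsilyl chloride, CC(C)(C)[Si](C)(C)Cl
Why: Standard silylation of phenols with silyl chloride and imidazole, which blocks both catechol oxygens so that later enolate and alkylation chemistry touches only the CH2CO2Me unit.

Step 3
Reactants: 3 methyl 2-[3,4-bis(tert-butyldimethylsilyloxy)phenyl]acetate
Product: 5 methyl 2-bromo-2-[3,4-bis(tert-butyldimethylsilyloxy)phenyl]acetate (racemic), via silyl ketene acetal 4 (not isolated)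
Conditions: LiHMDS, THF, −78 °C; TMSCl; then NBS, −78 to −40 °C; used promptly
Reagents that add atoms: N-bromosuccinimide, O=C1CCC(=O)N1Br (chlorotrimethylsilane, C[Si](C)(C)Cl, supplies only the silyl group of 4, which is lost again)
Why: α-Halogenation of an ester through its silyl ketene acetal, which should be brominated once by NBS at the benzylic α-carbon and not on the ring at low temperature; the new stereocentre is racemic on purpose.

Step 4
Reactants: 6 2,4,6-trihydroxybenzaldehyde; 7 prenyl bromide (1.0 equiv)
Product: 8 2,6-dihydroxy-4-(3-methylbut-2-enyloxy)benzaldehyde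
Conditions: K2CO3 (1.0 equiv), acetone, 0 °C to rt
Reagents that add atoms: none
Why: Williamson etherification; the 4-OH, para to the formyl group and not hydrogen-bonded, is the most acidic, so its phenoxide should be alkylated first when only one equivalent of bromide is offered.

Step 5
Reactants: 8 2,6-dihydroxy-4-(3-methylbut-2-enyloxy)benzaldehyde; 5 methyl 2-bromo-2-[3,4-bis(tert-butyldimethylsilyloxy)phenyl]acetate (1.0 equiv)
Product: 9 methyl 2-[3,4-bis(tert-butyldimethylsilyloxy)phenyl]-2-[2-formyl-3-hydroxy-5-(3-methylbut-2-enyloxy)phenoxy]acetate (racemic)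
Conditions: K2CO3 (1.2 equiv), acetone, rt
Reagents that add atoms: none
Why: Williamson etherification (SN2 at an activated α-bromo arylacetate) that forms the O1–C2 bond; the two ortho hydroxyls are equivalent, and after the first alkylation the remaining one is locked in the hydrogen bond to the formyl oxygen and is much harder to deprotonate, so mono-etherification is expected; C2 is racemic on purpose.

Step 6
Reactants: 9 methyl 2-[3,4-bis(tert-butyldimethylsilyloxy)phenyl]-2-[2-formyl-3-hydroxy-5-(3-methylbut-2-enyloxy)phenoxy]acetate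
Product: 10 methyl 2-[3,4-bis(tert-butyldimethylsilyloxy)phenyl]-2-[3-(tert-butyldimethylsilyloxy)-2-formyl-5-(3-methylbut-2-enyloxy)phenoxy]acetate (racemic)
Conditions: TBSCl (1.5 equiv), imidazole, DMAP (cat.), DMF, rt
Reagents that add atoms: tert-butyldimethylsilyl chloride, CC(C)(C)[Si](C)(C)Cl
Why: Silylation of the chelated phenol under forcing but non-basic conditions, which removes the acidic OH that would quench the carbene later and gives uniform fluoride-labile protection.

Step 7
Reactants: 10 methyl 2-[3,4-bis(tert-butyldimethylsilyloxy)phenyl]-2-[3-(tert-butyldimethylsilyloxy)-2-formyl-5-(3-methylbut-2-enyloxy)phenoxy]acetate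
Product: 11 2-[3,4-bis(tert-butyldimethylsilyloxy)phenyl]-2-[3-(tert-butyldimethylsilyloxy)-2-(hydroxymethyl)-5-(3-methylbut-2-enyloxy)phenoxy]ethan-1-ol (racemic)
Conditions: DIBAL-H (5 equiv), CH2Cl2, −78 to 0 °C; aq. Rochelle salt
Reagents that add atoms: none
Why: Hydride reduction of both the aryl aldehyde and the ester to primary alcohols with DIBAL-H; aryl silyl ethers and the prenyl ether are inert, and the cold, weakly nucleophilic aluminium alkoxide should not take over the neighbouring silyl group.

Step 8
Reactants: 11 2-[3,4-bis(tert-butyldimethylsilyloxy)phenyl]-2-[3-(tert-butyldimethylsilyloxy)-2-(hydroxymethyl)-5-(3-methylbut-2-enyloxy)phenoxy]ethan-1-ol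
Product: 12 rac-2-[3,4-bis(tert-butyldimethylsilyloxy)phenyl]-2-[3-(tert-butyldimethylsilyloxy)-2-formyl-5-(3-methylbut-2-enyloxy)phenoxy]acetaldehyde
Conditions: Dess–Martin periodinane (2.6 equiv), NaHCO3, CH2Cl2, 0 °C to rt; filtered and used at once
Reagents that add atoms: none
Why: Dess–Martin oxidation of the benzylic and the aliphatic primary alcohol under bicarbonate buffer stops at the aldehyde stage and is mild enough for the enolisable α-aryl-α-aryloxy aldehyde, whose configuration is racemic in any case.

Step 9
Reactants: 12 rac-2-[3,4-bis(tert-butyldimethylsilyloxy)phenyl]-2-[3-(tert-butyldimethylsilyloxy)-2-formyl-5-(3-methylbut-2-enyloxy)phenoxy]acetaldehyde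
Product: 13 (2R,3R)-2-[3,4-bis(tert-butyldimethylsilyloxy)phenyl]-5-(tert-butyldimethylsilyloxy)-3-hydroxy-7-(3-methylbut-2-enyloxy)chroman-4-one
Conditions: aminoindanol-derived N-pentafluorophenyl triazolium tetrafluoroborate (single antipode, 15 mol %), i-Pr2NEt (1 equiv), toluene, 4 Å MS, rt, Ar
Reagents that add atoms: none
Why: Proposed new method: the triazolylidene adds to the aryl formyl carbon (C4), proton transfer gives the enaminol (Breslow intermediate), this acyl-anion equivalent attacks the tethered aliphatic formyl carbon (C3) in a 6-exo-trig closure of ring C, and loss of the carbene releases the 3-hydroxychroman-4-one. The closest known reaction types are the enantioselective intramolecular crossed benzoin closure of ketone-tethered salicylaldehydes to 3-hydroxychroman-4-ones and carbene-catalysed dynamic kinetic resolutions of epimerisable carbonyl compounds; an aldehyde acceptor with a labile α-centre is not precedented. C2 is selected, not created: the α-aryl-α-aryloxy aldehyde should racemise through its enol under the amine faster than it cyclises, the chiral carbene (catalyst control) should cyclise mainly the enantiomer that leads to 2R, and after closure C2 is no longer α to a carbonyl and stays fixed. C3 is set in the C–C bond formation by the face of the formyl group presented to the catalyst-bound enaminol, and a 2,3-cis isomer can still relax through the enediol to the diequatorial trans (3R) ketol under the same base. The step needs the aryl aldehyde, not the aliphatic one, to become the acyl anion, since a Breslow intermediate at C3 could expel the aryloxide; the α,α-disubstitution at C2 hinders carbene addition to the aliphatic formyl group, while its high electrophilicity makes it the better acceptor, and the aryl-conjugated ketone is the more stable acyloin regioisomer. The absolute sense of induction cannot be predicted and is to be fixed by choosing the catalyst antipode.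

Step 10
Reactants: 13 (2R,3R)-2-[3,4-bis(tert-butyldimethylsilyloxy)phenyl]-5-(tert-butyldimethylsilyloxy)-3-hydroxy-7-(3-methylbut-2-enyloxy)chroman-4-one
Product: 14 (2R,3R)-2-(3,4-dihydroxyphenyl)-3,5-dihydroxy-7-(3-methylbut-2-enyloxy)chroman-4-one (CNP0296402.1)
Conditions: TBAF (3.3 equiv), AcOH (4 equiv), THF, 0 °C
Reagents that add atoms: none
Why: Fluoride-induced cleavage of the three aryl silyl ethers; the acetic acid buffer keeps the medium from turning basic, so C2 and C3 should not epimerise and ring C should not open, and neither the prenyl ether nor the alkene is touched.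

**Compound list**

1 | 3,4-dihydroxyphenylacetic acid | OC(=O)Cc1ccc(O)c(O)c1 | starting material
2 | methyl 3,4-dihydroxyphenylacetate | COC(=O)Cc1ccc(O)c(O)c1 | intermediate
3 | methyl 2-[3,4-bis(tert-butyldimethylsilyloxy)phenyl]acetate | COC(=O)Cc1ccc(O[Si](C)(C)C(C)(C)C)c(O[Si](C)(C)C(C)(C)C)c1 | intermediate
4 | 1-methoxy-1-(trimethylsilyloxy)-2-[3,4-bis(tert-butyldimethylsilyloxy)phenyl]ethene (silyl ketene acetal, E/Z mixture, not isolated) | COC(O[Si](C)(C)C)=Cc1ccc(O[Si](C)(C)C(C)(C)C)c(O[Si](C)(C)C(C)(C)C)c1 | intermediate
5 | methyl 2-bromo-2-[3,4-bis(tert-butyldimethylsilyloxy)phenyl]acetate (racemic) | COC(=O)C(Br)c1ccc(O[Si](C)(C)C(C)(C)C)c(O[Si](C)(C)C(C)(C)C)c1 | intermediate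
6 | 2,4,6-trihydroxybenzaldehyde | O=Cc1c(O)cc(O)cc1O | starting material
7 | prenyl bromide (1-bromo-3-methylbut-2-ene) | CC(C)=CCBr | starting material
8 | 2,6-dihydroxy-4-(3-methylbut-2-enyloxy)benzaldehyde | CC(C)=CCOc1cc(O)c(C=O)c(O)c1 | intermediate
9 | methyl 2-[3,4-bis(tert-butyldimethylsilyloxy)phenyl]-2-[2-formyl-3-hydroxy-5-(3-methylbut-2-enyloxy)phenoxy]acetate (racemic) | COC(=O)C(Oc1cc(OCC=C(C)C)cc(O)c1C=O)c1ccc(O[Si](C)(C)C(C)(C)C)c(O[Si](C)(C)C(C)(C)C)c1 | intermediate
10 | methyl 2-[3,4-bis(tert-butyldimethylsilyloxy)phenyl]-2-[3-(tert-butyldimethylsilyloxy)-2-formyl-5-(3-methylbut-2-enyloxy)phenoxy]acetate (racemic) | COC(=O)C(Oc1cc(OCC=C(C)C)cc(O[Si](C)(C)C(C)(C)C)c1C=O)c1ccc(O[Si](C)(C)C(C)(C)C)c(O[Si](C)(C)C(C)(C)C)c1 | intermediate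
11 | 2-[3,4-bis(tert-butyldimethylsilyloxy)phenyl]-2-[3-(tert-butyldimethylsilyloxy)-2-(hydroxymethyl)-5-(3-methylbut-2-enyloxy)phenoxy]ethan-1-ol (racemic) | OCC(Oc1cc(OCC=C(C)C)cc(O[Si](C)(C)C(C)(C)C)c1CO)c1ccc(O[Si](C)(C)C(C)(C)C)c(O[Si](C)(C)C(C)(C)C)c1 | intermediate
12 | rac-2-[3,4-bis(tert-butyldimethylsilyloxy)phenyl]-2-[3-(tert-butyldimethylsilyloxy)-2-formyl-5-(3-methylbut-2-enyloxy)phenoxy]acetaldehyde (key-step precursor) | O=CC(Oc1cc(OCC=C(C)C)cc(O[Si](C)(C)C(C)(C)C)c1C=O)c1ccc(O[Si](C)(C)C(C)(C)C)c(O[Si](C)(C)C(C)(C)C)c1 | intermediate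
13 | (2R,3R)-2-[3,4-bis(tert-butyldimethylsilyloxy)phenyl]-5-(tert-butyldimethylsilyloxy)-3-hydroxy-7-(3-methylbut-2-enyloxy)chroman-4-one (5,3',4'-tri-O-TBS-7-O-prenyltaxifolin) | CC(C)=CCOc1cc(O[Si](C)(C)C(C)(C)C)c2c(c1)O[C@H](c1ccc(O[Si](C)(C)C(C)(C)C)c(O[Si](C)(C)C(C)(C)C)c1)[C@@H](O)C2=O | intermediate
14 | (2R,3R)-2-(3,4-dihydroxyphenyl)-3,5-dihydroxy-7-(3-methylbut-2-enyloxy)chroman-4-one (CNP0296402.1) | CC(C)=CCOc1cc(O)c2c(c1)O[C@H](c1ccc(O)c(O)c1)[C@@H](O)C2=O | target

**Step count**

Total: 10 steps (9 if 2 is purchased). Longest linear sequence: 9 steps (steps 1–3 and 5–10, from 1 to 14).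

**Steps most likely to fail**

1. Step 9 (new method). Several processes may defeat it:
 - the carbene may add to the aliphatic formyl group, and the enaminol formed there may expel the aryloxide (internal redox);
 - acyl-anion formation at the hindered, electron-rich aryl aldehyde may be too slow;
 - the C2 enol may close onto the aryl aldehyde in an aldol reaction;
 - the catalyst may discriminate poorly between the interconverting C2 enantiomers.

 Fallback with known chemistry, from 12 back to 13: a samarium diiodide pinacol cyclisation of 12 (SmI2, t-BuOH, THF, −78 °C) would form the same C3–C4 bond through a ketyl radical and give the racemic 2-aryl-chromane-3,4-diol F1 as a diastereomer mixture. Selective oxidation of the benzylic C4 carbinol with activated MnO2 in CH2Cl2, followed by equilibration of C3 with Et3N, should give the racemic 2,3-trans ketol, which is 13 accompanied by its (2S,3S) enantiomer F2. Preparative HPLC on a chiral stationary phase separates the two, and the route is rejoined at 13.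

2. Step 5. The benzylic bromide may solvolyse or decompose before it is displaced, the phloroglucinol-type ring may be C-alkylated, or both ortho hydroxyls may be etherified.

 Fallback, from 3 (with 8) back to 9: hydroxylation of the potassium enolate of 3 (KHMDS, THF, −78 °C, then 2-(phenylsulfonyl)-3-phenyloxaziridine) would give the racemic mandelate ester F3. Mitsunobu etherification of 8 with F3 (PPh3, DIAD, THF, 0 °C to rt) then forms the O1–C2 bond at the non-chelated hydroxyl and delivers 9. Bromide 5 and step 3 are no longer needed.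

3. Step 7. The ortho silyl group may migrate from the phenol oxygen to the new benzylic alkoxide, and the very electron-rich benzylic alcohol may ionise on work-up or on silica.

 Fallback, from 10 back to 12, bypassing 11 and step 8: the aryl aldehyde of 10 is masked as the dimethyl acetal F4 (HC(OMe)3, MeOH, PPTS cat.). Partial reduction of the ester with DIBAL-H (1.1 equiv, toluene, −78 °C) stops at the aldehyde F5. Mild hydrolysis of the labile trialkoxybenzaldehyde acetal (wet silica gel, CH2Cl2) then releases 12.

**Further compounds**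

F1 | step 9 | 2-[3,4-bis(tert-butyldimethylsilyloxy)phenyl]-5-(tert-butyldimethylsilyloxy)-7-(3-methylbut-2-enyloxy)chromane-3,4-diol (racemic, diastereomer mixture) | CC(C)=CCOc1cc(O[Si](C)(C)C(C)(C)C)c2c(c1)OC(c1ccc(O[Si](C)(C)C(C)(C)C)c(O[Si](C)(C)C(C)(C)C)c1)C(O)C2O
F2 | step 9 | (2S,3S)-2-[3,4-bis(tert-butyldimethylsilyloxy)phenyl]-5-(tert-butyldimethylsilyloxy)-3-hydroxy-7-(3-methylbut-2-enyloxy)chroman-4-one (enantiomer of 13) | CC(C)=CCOc1cc(O[Si](C)(C)C(C)(C)C)c2c(c1)O[C@@H](c1ccc(O[Si](C)(C)C(C)(C)C)c(O[Si](C)(C)C(C)(C)C)c1)[C@H](O)C2=O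
F3 | step 5 | methyl 2-[3,4-bis(tert-butyldimethylsilyloxy)phenyl]-2-hydroxyacetate (racemic) | COC(=O)C(O)c1ccc(O[Si](C)(C)C(C)(C)C)c(O[Si](C)(C)C(C)(C)C)c1
F4 | step 7 | methyl 2-[3,4-bis(tert-butyldimethylsilyloxy)phenyl]-2-[3-(tert-butyldimethylsilyloxy)-2-(dimethoxymethyl)-5-(3-methylbut-2-enyloxy)phenoxy]acetate (racemic) | COC(=O)C(Oc1cc(OCC=C(C)C)cc(O[Si](C)(C)C(C)(C)C)c1C(OC)OC)c1ccc(O[Si](C)(C)C(C)(C)C)c(O[Si](C)(C)C(C)(C)C)c1
F5 | step 7 | 2-[3,4-bis(tert-butyldimethylsilyloxy)phenyl]-2-[3-(tert-butyldimethylsilyloxy)-2-(dimethoxymethyl)-5-(3-methylbut-2-enyloxy)phenoxy]acetaldehyde (racemic) | O=CC(Oc1cc(OCC=C(C)C)cc(O[Si](C)(C)C(C)(C)C)c1C(OC)OC)c1ccc(O[Si](C)(C)C(C)(C)C)c(O[Si](C)(C)C(C)(C)C)c1
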